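(S)-Hajos–Parrish ketone 1, vinylmagnesium bromide 2 and 7-hydroxycoumarin 3 are the building blocks. The retrosynthesis cuts the aryl ether C11–O bond (Mitsunobu), then the C8=C12 olefin (ketone methylenation), then the C9–C10 bond of ring B. That bond is traced back to a 1,2-shift of C10 from C8, so the precursor is a cyclopentanol bearing a C9–C11 epoxide on C8. The C8–C9 bond goes back to 2 and a C8 ketone, and the C5 and C4 methyls go back to cuprate and enolate chemistry on 1.
Enabling feature: in ring B, C9 is a tertiary stereocentre that carries the oxygenated carbon C11 and lies between quaternary C10 and sp2 C8. This is the array left behind when C10 moves from a C8 carbinol to the inner carbon of a C9–C11 epoxide (C8 ketone, free C11–OH).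
Forward order: ring A and the five-membered ring (C5, C6, C7, C8, C10) are already in 1. The C5 methyl, the two C4 methyls and the C3 alcohol are installed, then vinyl is added at C8 and the olefin epoxidised. Ring B then arises by enlargement of the cyclopentane, the ketone is methylenated, and 3 is attached last.
Stereochemistry: C10 comes from 1; C5 from cis-selective conjugate addition; C3 from a thermodynamically controlled reduction; C9 from a hydroxyl-directed epoxidation, transferred with inversion in the 1,2-shift. The C8 carbinol centre is transient.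

Key step: step 9

Remark: the target as drawn is a 4,4,5,10-tetramethyl cis-decalin. Carbons are numbered as in drimanes (ring A C1–C5 and C10, ring B C5–C10, C11 the CH2O carbon on C9, C12 the methylidene carbon). The hydrindane intermediates keep these numbers (C8 is the cyclopentanone carbon), and β denotes the face of the C10 methyl.

Step 1
Reactants: 1 (S)-Hajos–Parrish ketone
Product: 4 C8 ethylene ketal of 1 [(S)-7a'-methyl-2',3',7',7a'-tetrahydrospiro[1,3-dioxolane-2,1'-inden]-5'(6'H)-one]
Conditions: 2-ethyl-2-methyl-1,3-dioxolane (solvent), ethylene glycol (cat.), p-TsOH·H2O (cat.), rt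
Reagents that add atoms: 2-ethyl-2-methyl-1,3-dioxolane, CCC1(C)OCCO1
Why: acid-catalysed transketalisation should select the saturated cyclopentanone carbonyl (C8), which is more electrophilic than the vinylogous enone carbonyl, as is usual for this class of enediones; no stereocentre is formed.

Step 2
Reactants: 4 C8 ethylene ketal of 1
Product: 5 cis-hydrindane C3–C4 trimethylsilyl enol ether (5β,10β-dimethyl; C8 dioxolane)
Conditions: Me2CuLi (2.5 equiv), TMSCl (5 equiv), THF, −78 → −30 °C; Et3N, pH 7 work-up
Reagents that add atoms: lithium dimethylcuprate, [Li+].C[Cu-]C; chlorotrimethylsilane, C[Si](C)(C)Cl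
Why: chlorosilane-accelerated Gilman conjugate addition to the β,β-disubstituted enone should deliver the methyl group to C5 on the face of the C10 methyl, because only that trajectory leads to the cis-fused hydrindane enolate (the trans-fused one is strained), and silylation fixes the C3–C4 enolate regiochemistry.

Step 3
Reactants: 5 cis-hydrindane trimethylsilyl enol ether
Product: 9 5β,10β-dimethyl-4-methylidene cis-hydrindan-3-one C8 ethylene ketal, via lithium enolate 6 (not isolated), via Mannich base 7 (not isolated), via ammonium iodide 8 (not isolated)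
Conditions: MeLi (1.1 equiv), THF, 0 °C; Me2N=CH2+ I− (1.5 equiv), −78 °C → rt; MeI (excess), rt; sat. aq. NaHCO3, rt
Reagents that add atoms: Eschenmoser's salt (dimethyl(methylidene)ammonium iodide), C[N+](C)=C.[I-]
Why: Si–O cleavage by MeLi gives the regiodefined lithium enolate, which undergoes a Mannich reaction with the iminium salt at C4, and N-methylation followed by E1cB (Hofmann-type) elimination unveils the exocyclic enone; C4 becomes sp2, so no stereocentre is at stake.

Step 4
Reactants: 9 4-methylidene ketone
Product: 11 4,4,5β,10β-tetramethyl cis-hydrindan-3-one C8 ethylene ketal, via lithium enolate 10 (not isolated)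
Conditions: LiBH(s-Bu)3 (1.1 equiv), THF, −78 °C; MeI (5 equiv), DMPU, −78 → 0 °C
Reagents that add atoms: iodomethane, CI
Why: conjugate hydride reduction of the unhindered exocyclic enone generates only the tetrasubstituted C3–C4 enolate, which is C-methylated in situ (reductive alkylation), a regiochemistry that direct deprotonation could not guarantee; C4 then carries two identical methyls.

Step 5
Reactants: 11 4,4,5β,10β-tetramethyl ketone ketal
Product: 13 3β-hydroxy-4,4,5β,10β-tetramethyl cis-hydrindan-8-one, via hydroxy ketal 12 (not isolated)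
Conditions: Li, NH3(l), THF, MeOH, −78 → −33 °C; NH4Cl; then 2 M HCl, THF, rt
Reagents that add atoms: water, O
Why: dissolving-metal ketone reduction is governed by product stability and should give the equatorial 3β-alcohol (equatorial is β, cis to the C5 methyl, in the ring A chair that keeps the dioxolane carbon C8 equatorial and so avoids its syn-diaxial clash with a C4 methyl), after which aqueous acid hydrolyses the ketal without touching a stereocentre.

Step 6
Reactants: 13 3β-hydroxy-4,4,5β,10β-tetramethyl cis-hydrindan-8-one; 2 vinylmagnesium bromide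
Product: 14 8α-vinyl-4,4,5β,10β-tetramethyl cis-hydrindane-3β,8β-diol
Conditions: CeCl3 (anhydrous, 2 equiv), THF, rt; then 2 (4 equiv), −78 → 0 °C; aq. NH4Cl
Reagents that add atoms: none
Why: CeCl3-promoted Grignard 1,2-addition curbs enolisation of the hindered cyclopentanone (the first equivalent only forms the C3 alkoxide), and the vinyl group should enter C8 from the α face, away from the two pseudo-axial angular methyls on C10 and C5 that shield the β face, leaving the tertiary hydroxyl β.

Step 7
Reactants: 14 8α-vinyl 3β,8β-diol
Product: 15 3β-acetoxy-8α-vinyl-4,4,5β,10β-tetramethyl cis-hydrindan-8β-ol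
Conditions: Ac2O (3 equiv), pyridine, DMAP (cat.), CH2Cl2, rt
Reagents that add atoms: acetic anhydride, CC(=O)OC(C)=O
Why: DMAP-catalysed acylation should take the equatorial secondary C3 hydroxyl and leave the tertiary C8 carbinol, flanked by quaternary C10, untouched, which installs the acetate of the target before any other hydroxyl exists.

Step 8
Reactants: 15 3β-acetoxy-8α-vinyl 8β-ol
Product: 16 3β-acetoxy-8α-[(R)-oxiran-2-yl]-4,4,5β,10β-tetramethyl cis-hydrindan-8β-ol (9R; epoxide between C9 and C11)
Conditions: VO(acac)2 (5 mol %), t-BuOOH (1.5 equiv, decane), toluene, 0 °C → rt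
Reagents that add atoms: tert-butyl hydroperoxide, CC(C)(C)OO
Why: in this hydroxyl-directed vanadium-catalysed epoxidation the peroxide is delivered from the C8 vanadate ester in the rotamer with an O–C8–C9=C11 dihedral near 50° that places the small C7 methylene anti to C11 and the quaternary C10 below the olefin plane away from the metal (the erythro-type preference of such epoxidations when no cis substituent is present), which for the 8β-carbinol should give the 9R epoxide.

Step 9
Reactants: 16 (9R)-epoxy alcohol
Product: 17 3β-acetoxy-9β-(hydroxymethyl)-4,4,5β,10β-tetramethyl cis-decalin-8-one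
Conditions: BF3·OEt2 (0.3 equiv), CH2Cl2, −78 → −40 °C; sat. aq. NaHCO3 at −40 °C
Reagents that add atoms: none
Why: BF3 coordinates the epoxide oxygen, and as the C9–O bond lengthens the C8–C10 σ bond, held antiperiplanar to it, shifts to C9 while the carbinol oxygen becomes the C8 carbonyl, so no free cation intervenes. The closest known reaction type is the Lewis acid-promoted semipinacol rearrangement of tertiary 2,3-epoxy alcohols to β-hydroxy ketones, including the enlargement of 1-oxiranylcycloalkanols to 2-(hydroxymethyl)cycloalkanones. Ring B (C5–C10) arises by one-carbon ring expansion of the cyclopentane: C9 is inserted between C8 and C10 by a suprafacial 1,2-alkyl shift, not by an end-to-end cyclisation. The only new stereocentre, C9, is set by the epoxide, since C10 arrives anti to the departing oxygen (inversion at C9, retention at C10), which places the CH2OH group β, cis to the C10 methyl, while the C8 configuration is erased. The step needs C9–O rather than C11–O cleavage and migration of C10 rather than C7; the first is secured because only ionisation at C9 is assisted by the shift, the second by the higher migratory aptitude of the quaternary carbon and by the less crowded rotamer (C7 anti to C11) being the one that aligns C10. The acetate is inert, and low temperature with a buffered quench should protect the β-hydroxy ketone from dehydration and retro-aldol cleavage.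

Step 10
Reactants: 17 9β-(hydroxymethyl) 8-ketone
Product: 18 3β-acetoxy-9β-(hydroxymethyl)-4,4,5β,10β-tetramethyl-8-methylidene cis-decalin
Conditions: Zn, CH2Br2, TiCl4 (pre-formed reagent, 4 equiv), THF/CH2Cl2, 0 °C → rt
Reagents that add atoms: dibromomethane, BrCBr
Why: the Takai–Lombardo methylenation reagent is non-basic, so the C9 centre α to the ketone should not epimerise and the β-hydroxy ketone should neither dehydrate nor fragment, and it tolerates the acetate and a free hydroxyl at the cost of extra reagent.

Step 11
Reactants: 18 homoallylic alcohol; 3 7-hydroxycoumarin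
Product: 19 7-((3β-acetoxy-4,4,5β,10β-tetramethyl-8-methylidene cis-decalin-9β-yl)methoxy)coumarin; 3S,5S,9S,10R
Conditions: PPh3 (1.5 equiv), DIAD (1.5 equiv), THF, 0 °C → rt
Reagents that add atoms: none
Why: in this Mitsunobu etherification the acidic phenol (pKa about 8) displaces the oxyphosphonium ion by SN2 at primary C11, the only free hydroxyl, so no stereocentre is touched and the acetate and exocyclic olefin are spectators.

Compound list
1 | (S)-7a-methyl-2,3,7,7a-tetrahydro-1H-indene-1,5(6H)-dione ((S)-Hajos–Parrish ketone) | C[C@]12CCC(=O)C=C1CCC2=O | starting material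
2 | vinylmagnesium bromide | C=C[Mg]Br | starting material
3 | 7-hydroxycoumarin | Oc1ccc2ccc(=O)oc2c1 | starting material
4 | C8 ethylene ketal of 1, (S)-7a'-methyl-2',3',7',7a'-tetrahydrospiro[1,3-dioxolane-2,1'-inden]-5'(6'H)-one | O1CCOC12CCC3=CC(=O)CC[C@]23C | intermediate
5 | cis-hydrindane C3–C4 trimethylsilyl enol ether, 5β,10β-dimethyl, C8 dioxolane | O1CCOC12CC[C@]3(C)C=C(O[Si](C)(C)C)CC[C@]23C | intermediate
6 | lithium C3–C4 enolate of the 5β,10β-dimethyl ketal ketone (formed in situ) | O1CCOC12CC[C@]3(C)C=C([O-])CC[C@]23C.[Li+] | intermediate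
7 | 4-(dimethylaminomethyl)-5β,10β-dimethyl cis-hydrindan-3-one C8 ketal, C4 epimers (formed in situ) | O1CCOC12CC[C@]3(C)C(CN(C)C)C(=O)CC[C@]23C | intermediate
8 | 4-(trimethylammoniomethyl)-5β,10β-dimethyl cis-hydrindan-3-one C8 ketal iodide (formed in situ) | O1CCOC12CC[C@]3(C)C(C[N+](C)(C)C)C(=O)CC[C@]23C.[I-] | intermediate
9 | 5β,10β-dimethyl-4-methylidene cis-hydrindan-3-one C8 ethylene ketal | O1CCOC12CC[C@]3(C)C(=C)C(=O)CC[C@]23C | intermediate
10 | lithium C3–C4 enolate bearing the C4 methyl (formed in situ) | O1CCOC12CC[C@]3(C)C(C)=C([O-])CC[C@]23C.[Li+] | intermediate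
11 | 4,4,5β,10β-tetramethyl cis-hydrindan-3-one C8 ethylene ketal | O1CCOC12CC[C@]3(C)C(C)(C)C(=O)CC[C@]23C | intermediate
12 | 3β-hydroxy-4,4,5β,10β-tetramethyl cis-hydrindane C8 ethylene ketal (formed in situ) | O1CCOC12CC[C@]3(C)C(C)(C)[C@@H](O)CC[C@]23C | intermediate
13 | 3β-hydroxy-4,4,5β,10β-tetramethyl cis-hydrindan-8-one | O=C1CC[C@]2(C)C(C)(C)[C@@H](O)CC[C@]12C | intermediate
14 | 8α-vinyl-4,4,5β,10β-tetramethyl cis-hydrindane-3β,8β-diol | O[C@@]1(C=C)CC[C@]2(C)C(C)(C)[C@@H](O)CC[C@]12C | intermediate
15 | 3β-acetoxy-8α-vinyl-4,4,5β,10β-tetramethyl cis-hydrindan-8β-ol | O[C@@]1(C=C)CC[C@]2(C)C(C)(C)[C@@H](OC(C)=O)CC[C@]12C | intermediate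
16 | 3β-acetoxy-8α-[(R)-oxiran-2-yl]-4,4,5β,10β-tetramethyl cis-hydrindan-8β-ol (9R epoxide, precursor of the key step) | O[C@@]1([C@H]3CO3)CC[C@]2(C)C(C)(C)[C@@H](OC(C)=O)CC[C@]12C | intermediate
17 | 3β-acetoxy-9β-(hydroxymethyl)-4,4,5β,10β-tetramethyl cis-decalin-8-one (product of the key step) | O=C1CC[C@]2(C)C(C)(C)[C@@H](OC(C)=O)CC[C@]2(C)[C@H]1CO | intermediate
18 | 3β-acetoxy-9β-(hydroxymethyl)-4,4,5β,10β-tetramethyl-8-methylidene cis-decalin | C=C1CC[C@]2(C)C(C)(C)[C@@H](OC(C)=O)CC[C@]2(C)[C@H]1CO | intermediate
19 | 7-((3β-acetoxy-4,4,5β,10β-tetramethyl-8-methylidene cis-decalin-9β-yl)methoxy)coumarin, 3S,5S,9S,10R | C=C1CC[C@]2(C)C(C)(C)[C@@H](OC(C)=O)CC[C@]2(C)[C@H]1COc1ccc2ccc(=O)oc2c1 | target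

Total step count: 11 steps.
Longest linear sequence: 11 steps, from 1 to 19; 2 and 3 enter as purchased reagents.

Steps most likely to fail

Step 8. The risk is poor or reversed facial selectivity in the delivery of oxygen to the vinyl group, since the two carbinol substituents C10 and C7 are both carbon and the sense also hinges on the C8 configuration set in step 6. The fallback sets out from 15 and comes back at 16. The olefin is epoxidised without relying on direction (mCPBA, NaHCO3, CH2Cl2, 0 °C → rt) to a mixture of 16 and its C9 epimer, the (9S)-epoxide F1. A hydrolytic kinetic resolution of the terminal epoxide (Jacobsen) follows, with (salen)Co(OAc) of trivalent cobalt (salen = N,N'-bis(3,5-di-tert-butylsalicylidene)cyclohexane-1,2-diamine dianion). The antipode of the catalyst that consumes the 9S series is chosen, with water in slight excess over F1. It opens F1 at C11 to the polar 8,9,11-triol F2, which is removed by chromatography, and leaves 16. The C9 configuration is then fixed by the catalyst and not by the substrate.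

Step 9. The risk is diversion of the activated epoxide (external attack at C11, migration of C7 in place of C10) or loss of the product through dehydration or retro-aldol cleavage of the β-hydroxy ketone. The fallback sets out from 16 and comes back at 19, keeping the same C10 shift but with a sulfonate as the leaving group. The caesium salt of 3 (Cs2CO3, DMF, 70 °C) opens the epoxide at C11 to the 8,9-diol aryl ether F3. The secondary C9 hydroxyl is mesylated (MsCl, Et3N, CH2Cl2, 0 °C) to the C9 mesylate F4. Et2AlCl (CH2Cl2, −78 → 0 °C) then promotes the pinacol-type 1,2-shift of C10 from C8 to C9 with inversion, giving the 8-keto aryl ether F5. Methylenation of F5 as in step 10 (Zn, CH2Br2, TiCl4) gives 19.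

Step 4. The risk is slow C-methylation of the congested tetrasubstituted enolate, which would let proton exchange (and then methylation at C2) and O-methylation compete. The fallback sets out from 9 and comes back at 11, forming no bond to C4 by SN2. Luche reduction (NaBH4, CeCl3·7H2O, MeOH, 0 °C) gives the 4-methylidene 3-ol F6, either C3 epimer being acceptable. Hydroxyl-directed Simmons–Smith cyclopropanation (Et2Zn, CH2I2, CH2Cl2) gives the spirocyclopropyl carbinol F7. Hydrogenolysis of the unhindered CH2–CH2 bond (H2, PtO2, AcOH) unveils the geminal methyls in the 4,4-dimethyl 3-ol F8. Oxidation with Dess–Martin periodinane returns 11.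

Further compounds
F1 | step 8 | 3β-acetoxy-8α-[(S)-oxiran-2-yl]-4,4,5β,10β-tetramethyl cis-hydrindan-8β-ol (C9 epimer of 16) | O[C@@]1([C@@H]3CO3)CC[C@]2(C)C(C)(C)[C@@H](OC(C)=O)CC[C@]12C
F2 | step 8 | 3β-acetoxy-8α-[(S)-1,2-dihydroxyethyl]-4,4,5β,10β-tetramethyl cis-hydrindan-8β-ol | O[C@@]1([C@@H](O)CO)CC[C@]2(C)C(C)(C)[C@@H](OC(C)=O)CC[C@]12C
F3 | step 9 | 3β-acetoxy-8α-[(R)-1-hydroxy-2-(coumarin-7-yloxy)ethyl]-4,4,5β,10β-tetramethyl cis-hydrindan-8β-ol | O[C@@]1([C@H](O)COc2ccc3ccc(=O)oc3c2)CC[C@]4(C)C(C)(C)[C@@H](OC(C)=O)CC[C@]14C
F4 | step 9 | C9 methanesulfonate of F3 | O[C@@]1([C@H](OS(C)(=O)=O)COc2ccc3ccc(=O)oc3c2)CC[C@]4(C)C(C)(C)[C@@H](OC(C)=O)CC[C@]14C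
F5 | step 9 | 7-((3β-acetoxy-4,4,5β,10β-tetramethyl-8-oxo cis-decalin-9β-yl)methoxy)coumarin | O=C1CC[C@]2(C)C(C)(C)[C@@H](OC(C)=O)CC[C@]2(C)[C@H]1COc1ccc2ccc(=O)oc2c1
F6 | step 4 | 5β,10β-dimethyl-4-methylidene cis-hydrindan-3-ol C8 ethylene ketal (C3 configuration open) | O1CCOC12CC[C@]3(C)C(=C)C(O)CC[C@]23C
F7 | step 4 | 4-spirocyclopropyl-5β,10β-dimethyl cis-hydrindan-3-ol C8 ethylene ketal (C3 configuration open) | O1CCOC12CC[C@]3(C)C4(CC4)C(O)CC[C@]23C
F8 | step 4 | 4,4,5β,10β-tetramethyl cis-hydrindan-3-ol C8 ethylene ketal (C3 configuration open; the 3β epimer is 12) | O1CCOC12CC[C@]3(C)C(C)(C)C(O)CC[C@]23C
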